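**Plan**

- Retrosynthesis: remove the two phenol PMB ethers; cut the two enol-ester C(=O)–O bonds to give a di-O-PMB-atromentin and lithium (2Z,4S,5S)-4,5-epoxyhex-2-enoate; then, at the tetraoxybenzene (leuco) level, cut two bonds of the central ring: one C=O carbon to its acyloxy-bearing neighbour, and the other C=O carbon to its aryl-bearing neighbour. This divides the six ring carbons 4 + 2.
- Enabling feature: the central six-membered ring carries O, aryl, O, O, aryl, O in sequence. The adjacent C(O)–C(aryl) pair is an aryl siloxyalkyne (Ar–C≡C–OSi). The other four carbons, O=C–C(O)=C(Ar)–C(O), are an alkoxy(siloxyvinyl)ketene stored as a squarate-derived 2-alkoxy-3-aryl-4-siloxycyclobutenone. The symmetric 2,5-dihydroxyquinone makes later differentiation of the four ring oxygens unnecessary.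
- Forward: 4-iodophenol gives the aryl iodide and from it the siloxyalkyne; diisopropyl squarate gives the cyclobutenone; thermal benzannulation builds the central ring; PhI(OAc)2 sets the quinone level; fluoride frees the two enolic OH groups; these are acylated; DDQ unmasks the phenols last.
- Stereochemistry: all four stereocentres (two identical trans-epoxides) come from one Sharpless epoxidation of (E)-but-2-en-1-ol with L-(+)-diisopropyl tartrate; both Z-olefins come from a Still–Gennari olefination.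

Key step: step 7

Remark: the squarate-derived cyclobutenones and the pericyclic intermediates carry one transient stereocentre and are used as racemates (the tertiary carbinol as a diastereomer mixture); this centre becomes an aromatic carbon in the benzannulation.

**Route**

Step 1
Reactants: 1 4-iodophenol
Product: 2 1-iodo-4-[(4-methoxybenzyl)oxy]benzene
Conditions: 4-methoxybenzyl chloride, K2CO3, DMF, rt
Reagents that add atoms: 4-methoxybenzyl chloride, COc1ccc(CCl)cc1
Why: Williamson ether synthesis, SN2 attack of the phenoxide on the benzylic chloride, installs a phenol mask that can later be removed oxidatively under neutral conditions.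

Step 2
Reactants: 2 1-iodo-4-[(4-methoxybenzyl)oxy]benzene
Product: 4 1-ethynyl-4-[(4-methoxybenzyl)oxy]benzene, via silylated alkyne 3 (not isolated)
Conditions: ethynyltrimethylsilane, PdCl2(PPh3)2 (cat.), CuI (cat.), Et3N, THF, rt; then K2CO3 (cat.), MeOH, rt
Reagents that add atoms: ethynyltrimethylsilane, C#C[Si](C)(C)C
Why: Sonogashira coupling (oxidative addition of the aryl iodide to zerovalent palladium, copper acetylide transmetalation, reductive elimination) followed in the same flask by methoxide-mediated protodesilylation of the alkynyl C–Si bond.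

Step 3
Reactants: 4 1-ethynyl-4-[(4-methoxybenzyl)oxy]benzene
Product: 7 triisopropyl[({4-[(4-methoxybenzyl)oxy]phenyl}ethynyl)oxy]silane, via lithium acetylide 5 (not isolated), via lithium ynolate 6 (not isolated)
Conditions: LiN(SiMe3)2, THF, −78 °C; LiOOt-Bu (from t-BuOOH + LiN(SiMe3)2), −78 → 0 °C; i-Pr3SiOTf, −78 → 0 °C
Reagents that add atoms: tert-butyl hydroperoxide, CC(C)(C)OO; triisopropylsilyl trifluoromethanesulfonate, CC(C)[Si](OS(=O)(=O)C(F)(F)F)(C(C)C)C(C)C
Why: Julia-type oxidation of a lithium acetylide by lithium tert-butyl peroxide (the acetylide carbon attacks the peroxide oxygen and expels tert-butoxide) should give the ynolate, which the bulky silyl triflate captures on oxygen to give the siloxyalkyne.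

Step 4
Reactants: 8 3,4-di(propan-2-yloxy)cyclobut-3-ene-1,2-dione (diisopropyl squarate)
Product: 9 4-hydroxy-2,3-di(propan-2-yloxy)cyclobut-2-en-1-one (racemic)
Conditions: LiAlH(Ot-Bu)3, THF, −78 → −20 °C; pH 7 aqueous work-up
Reagents that add atoms: none
Why: chemoselective 1,2-mono-reduction of a squarate ester by a bulky, mild hydride donor, as used for semisquarate synthesis, should stop at the hydroxycyclobutenone because the remaining carbonyl is a deactivated vinylogous ester; the new stereocentre is racemic and is erased later.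

Step 5
Reactants: 9 4-hydroxy-2,3-di(propan-2-yloxy)cyclobut-2-en-1-one
Product: 10 4-[(tert-butyldimethylsilyl)oxy]-2,3-di(propan-2-yloxy)cyclobut-2-en-1-one (racemic)
Conditions: t-BuMe2SiCl, imidazole, DMF, 0 °C → rt
Reagents that add atoms: tert-butyldimethylsilyl chloride, CC(C)(C)[Si](C)(C)Cl
Why: standard imidazole-promoted silylation of a secondary alcohol caps the oxygen so that the later vinylketene cannot lactonise to a butenolide.

Step 6
Reactants: 10 4-[(tert-butyldimethylsilyl)oxy]-2,3-di(propan-2-yloxy)cyclobut-2-en-1-one; 2 1-iodo-4-[(4-methoxybenzyl)oxy]benzene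
Product: 13 4-[(tert-butyldimethylsilyl)oxy]-3-{4-[(4-methoxybenzyl)oxy]phenyl}-2-(propan-2-yloxy)cyclobut-2-en-1-one (racemic), via aryllithium 11 (not isolated), via tertiary carbinol 12 (not isolated)
Conditions: 2, t-BuLi (2 equiv), THF, −78 °C; then 10, −78 °C; then 2 M aq. HCl, THF, 0 °C
Reagents that add atoms: water, O
Why: iodine–lithium exchange, 1,2-addition of the aryllithium to the vinylogous ester carbonyl and acid-mediated hydrolytic 1,3-carbonyl transposition with loss of propan-2-ol (the squarate counterpart of the Stork–Danheiser sequence, through an aryl- and alkoxy-stabilised cyclobutenyl cation) should place the aryl group beta and the isopropoxy group alpha to the new ketone; 1,2- and 1,4-addition lead to the same constitution because the siloxy-bearing carbon is bonded to both termini.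

Step 7
Reactants: 13 4-[(tert-butyldimethylsilyl)oxy]-3-{4-[(4-methoxybenzyl)oxy]phenyl}-2-(propan-2-yloxy)cyclobut-2-en-1-one; 7 triisopropyl[({4-[(4-methoxybenzyl)oxy]phenyl}ethynyl)oxy]silane
Product: 18 2-[(tert-butyldimethylsilyl)oxy]-3,6-bis{4-[(4-methoxybenzyl)oxy]phenyl}-4-(propan-2-yloxy)-5-[(triisopropylsilyl)oxy]phenol, via vinylketene 14 (not isolated), via vinylcyclobutenone 15 (not isolated), via dienylketene 16 (not isolated), via cyclohexadienone 17 (not isolated)
Conditions: 7 (1.3 equiv), degassed PhMe, 80 → 110 °C, Ar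
Reagents that add atoms: none
Why: Danheiser benzannulation: on heating, 13 should undergo 4π-conrotatory ring opening with the 4-siloxy group rotating outward to give the (E)-siloxyvinyl alkoxyketene 14, whose ketene C=C adds to the electron-rich siloxyalkyne 7 in a regiospecific [2+2] cycloaddition (ketene carbonyl carbon to the nucleophilic aryl-bearing alkyne carbon, alkoxy-bearing ketene carbon to the siloxy-bearing alkyne carbon), so that this one event forms both new ring bonds and closes the transient four-membered ring of 15. A second 4π opening of 15, with the isopropoxy group outward and the vinyl group therefore inward, should give dienylketene 16, which closes the six-membered ring by thermal 6π-disrotatory electrocyclisation of the ketene carbon onto the siloxy-bearing vinyl terminus, and a proton shift aromatises cyclohexadienone 17 to phenol 18. The closest known reaction type is the thermal cyclobutenone–siloxyalkyne benzannulation that gives resorcinol monosilyl ethers, together with the ring openings of squarate-derived 4-oxycyclobutenones used in hydroquinone synthesis. No stereocentre survives, since the racemic siloxy-bearing carbon of 13 becomes an aromatic carbon. The step needs regioselectivity, secured by the polarity match of ketene and ynol ether (aryl ends up ortho and siloxy meta to the new hydroxyl), and chemoselectivity against butenolide formation and arene participation, secured by the silyl cap on the 4-oxygen and by the aryl group sitting on C-3, from where no six-electron closure onto the arene is possible.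

Step 8
Reactants: 18 2-[(tert-butyldimethylsilyl)oxy]-3,6-bis{4-[(4-methoxybenzyl)oxy]phenyl}-4-(propan-2-yloxy)-5-[(triisopropylsilyl)oxy]phenol
Product: 20 2,5-dihydroxy-3,6-bis{4-[(4-methoxybenzyl)oxy]phenyl}cyclohexa-2,5-diene-1,4-dione, via bis(silyloxy)quinone 19 (not isolated)
Conditions: PhI(OAc)2, MeCN/H2O (4:1), 0 °C; then crude quinone, Bu4NF, AcOH, THF, 0 °C; dilute acid work-up
Reagents that add atoms: water, O
Why: oxidative dealkylation of a 4-alkoxyphenol by the trivalent iodine reagent (water adds para to the activated phenol and the hemiketal collapses with loss of propan-2-ol) should give the para-quinone, whose two vinylogous silyl esters are then cleaved by buffered fluoride while the PMB aryl ethers remain.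

Step 9
Reactants: 21 (2E)-but-2-en-1-ol
Product: 22 [(2S,3S)-3-methyloxiran-2-yl]methanol
Conditions: Ti(Oi-Pr)4 (cat.), L-(+)-diisopropyl tartrate (cat.), t-BuOOH, 4 Å MS, CH2Cl2, −20 °C; non-aqueous work-up, distillation
Reagents that add atoms: tert-butyl hydroperoxide, CC(C)(C)OO
Why: Sharpless asymmetric epoxidation, in which the titanium–L-(+)-tartrate complex delivers oxygen to the face of the E-allylic alcohol that gives the (2S,3S) epoxide (reagent control) and the trans relationship follows from stereospecific syn oxygen transfer to the E-olefin.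

Step 10
Reactants: 22 [(2S,3S)-3-methyloxiran-2-yl]methanol
Product: 23 (2R,3S)-3-methyloxirane-2-carbaldehyde
Conditions: Dess–Martin periodinane, NaHCO3, CH2Cl2, 0 °C → rt; pentane, filtration, used at once as a solution
Reagents that add atoms: none
Why: Dess–Martin oxidation is a neutral, non-epimerising way to the volatile epoxy aldehyde, whose configuration is unchanged (the descriptor at C-2 changes only because of ligand priorities).

Step 11
Reactants: 23 (2R,3S)-3-methyloxirane-2-carbaldehyde
Product: 24 methyl (2Z)-3-[(2S,3S)-3-methyloxiran-2-yl]prop-2-enoate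
Conditions: (CF3CH2O)2P(O)CH2CO2Me, KN(SiMe3)2, 18-crown-6, THF, −78 °C
Reagents that add atoms: methyl bis(2,2,2-trifluoroethyl)phosphonoacetate, COC(=O)CP(=O)(OCC(F)(F)F)OCC(F)(F)F
Why: Still–Gennari variant of the Horner–Wadsworth–Emmons olefination, in which the electron-poor phosphonate and the dissociated potassium counter-ion make elimination from the kinetic adduct faster than equilibration, so the Z-enoate should be formed.

Step 12
Reactants: 24 methyl (2Z)-3-[(2S,3S)-3-methyloxiran-2-yl]prop-2-enoate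
Product: 25 lithium (2Z)-3-[(2S,3S)-3-methyloxiran-2-yl]prop-2-enoate
Conditions: LiOH·H2O (1.0 equiv), THF/H2O, 0 °C; freeze-drying
Reagents that add atoms: lithium hydroxide, [Li+].[OH-]
Why: ester saponification by acyl–oxygen cleavage, with the product kept as the dry lithium carboxylate because the free Z-epoxy acid lactonises readily under acid.

Step 13
Reactants: 20 2,5-dihydroxy-3,6-bis{4-[(4-methoxybenzyl)oxy]phenyl}cyclohexa-2,5-diene-1,4-dione; 25 lithium (2Z)-3-[(2S,3S)-3-methyloxiran-2-yl]prop-2-enoate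
Product: 27 2,5-bis{4-[(4-methoxybenzyl)oxy]phenyl}-3,6-dioxocyclohexa-1,4-diene-1,4-diyl bis{(2Z)-3-[(2S,3S)-3-methyloxiran-2-yl]prop-2-enoate}, via mixed anhydride 26 (not isolated)
Conditions: 25 (2.4 equiv), 2,4,6-Cl3C6H2COCl (2.4 equiv), THF, 0 °C; then 20, Et3N, THF/PhMe, 0 °C → rt, no DMAP
Reagents that add atoms: none
Why: Yamaguchi-type mixed-anhydride acylation, in which the two quinone hydroxyls (vinylogous carboxylic acids, the only groups ionised by Et3N) attack the unhindered enoyl carbonyl of the mixed anhydride to give the vinylogous anhydrides, while leaving out a nucleophilic catalyst should avoid Z-to-E isomerisation by conjugate addition.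

Step 14
Reactants: 27 2,5-bis{4-[(4-methoxybenzyl)oxy]phenyl}-3,6-dioxocyclohexa-1,4-diene-1,4-diyl bis{(2Z)-3-[(2S,3S)-3-methyloxiran-2-yl]prop-2-enoate}
Product: 28 2,5-bis(4-hydroxyphenyl)-3,6-dioxocyclohexa-1,4-diene-1,4-diyl bis{(2Z)-3-[(2S,3S)-3-methyloxiran-2-yl]prop-2-enoate} (CNP0407724.1)
Conditions: DDQ (3 equiv), CH2Cl2/pH 7 phosphate buffer (10:1), 0 °C → rt
Reagents that add atoms: none
Why: oxidative cleavage of the 4-methoxybenzyl ethers by DDQ (hydride abstraction at the electron-rich benzylic carbon, hydrolysis of the oxocarbenium ion) runs under neutral, non-nucleophilic conditions that the quinone, the enol esters, the Z-enoates and the epoxides should tolerate.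

**Compound list**

1 | 4-iodophenol | Oc1ccc(I)cc1 | starting material
2 | 1-iodo-4-[(4-methoxybenzyl)oxy]benzene | COc1ccc(COc2ccc(I)cc2)cc1 | intermediate
3 | ({4-[(4-methoxybenzyl)oxy]phenyl}ethynyl)trimethylsilane | COc1ccc(COc2ccc(C#C[Si](C)(C)C)cc2)cc1 | intermediate
4 | 1-ethynyl-4-[(4-methoxybenzyl)oxy]benzene | COc1ccc(COc2ccc(C#C)cc2)cc1 | intermediate
5 | lithium {4-[(4-methoxybenzyl)oxy]phenyl}acetylide | [Li]C#Cc1ccc(OCc2ccc(OC)cc2)cc1 | intermediate
6 | lithium 2-{4-[(4-methoxybenzyl)oxy]phenyl}ethynolate | [Li+].[O-]C#Cc1ccc(OCc2ccc(OC)cc2)cc1 | intermediate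
7 | triisopropyl[({4-[(4-methoxybenzyl)oxy]phenyl}ethynyl)oxy]silane | CC(C)[Si](OC#Cc1ccc(OCc2ccc(OC)cc2)cc1)(C(C)C)C(C)C | intermediate
8 | 3,4-di(propan-2-yloxy)cyclobut-3-ene-1,2-dione (diisopropyl squarate) | CC(C)OC1=C(OC(C)C)C(=O)C1=O | starting material
9 | 4-hydroxy-2,3-di(propan-2-yloxy)cyclobut-2-en-1-one (racemic) | CC(C)OC1=C(OC(C)C)C(O)C1=O | intermediate
10 | 4-[(tert-butyldimethylsilyl)oxy]-2,3-di(propan-2-yloxy)cyclobut-2-en-1-one (racemic) | CC(C)OC1=C(OC(C)C)C(O[Si](C)(C)C(C)(C)C)C1=O | intermediate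
11 | {4-[(4-methoxybenzyl)oxy]phenyl}lithium | [Li]c1ccc(OCc2ccc(OC)cc2)cc1 | intermediate
12 | 4-[(tert-butyldimethylsilyl)oxy]-1-{4-[(4-methoxybenzyl)oxy]phenyl}-2,3-di(propan-2-yloxy)cyclobut-2-en-1-ol (racemic, diastereomer mixture) | OC1(c2ccc(OCc3ccc(OC)cc3)cc2)C(OC(C)C)=C(OC(C)C)C1O[Si](C)(C)C(C)(C)C | intermediate
13 | 4-[(tert-butyldimethylsilyl)oxy]-3-{4-[(4-methoxybenzyl)oxy]phenyl}-2-(propan-2-yloxy)cyclobut-2-en-1-one (racemic) | O=C1C(OC(C)C)=C(c2ccc(OCc3ccc(OC)cc3)cc2)C1O[Si](C)(C)C(C)(C)C | intermediate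
14 | (3E)-4-[(tert-butyldimethylsilyl)oxy]-3-{4-[(4-methoxybenzyl)oxy]phenyl}-2-(propan-2-yloxy)buta-1,3-dien-1-one | O=C=C(OC(C)C)/C(c1ccc(OCc2ccc(OC)cc2)cc1)=C/O[Si](C)(C)C(C)(C)C | intermediate
15 | 4-[(E)-2-[(tert-butyldimethylsilyl)oxy]-1-{4-[(4-methoxybenzyl)oxy]phenyl}ethenyl]-2-{4-[(4-methoxybenzyl)oxy]phenyl}-4-(propan-2-yloxy)-3-[(triisopropylsilyl)oxy]cyclobut-2-en-1-one (racemic) | O=C1C(c2ccc(OCc3ccc(OC)cc3)cc2)=C(O[Si](C(C)C)(C(C)C)C(C)C)C1(OC(C)C)/C(c1ccc(OCc2ccc(OC)cc2)cc1)=C/O[Si](C)(C)C(C)(C)C | intermediate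
16 | (3Z,5E)-6-[(tert-butyldimethylsilyl)oxy]-2,5-bis{4-[(4-methoxybenzyl)oxy]phenyl}-4-(propan-2-yloxy)-3-[(triisopropylsilyl)oxy]hexa-1,3,5-trien-1-one | O=C=C(c1ccc(OCc2ccc(OC)cc2)cc1)/C(O[Si](C(C)C)(C(C)C)C(C)C)=C(OC(C)C)\C(c1ccc(OCc2ccc(OC)cc2)cc1)=C\O[Si](C)(C)C(C)(C)C | intermediate
17 | 6-[(tert-butyldimethylsilyl)oxy]-2,5-bis{4-[(4-methoxybenzyl)oxy]phenyl}-4-(propan-2-yloxy)-3-[(triisopropylsilyl)oxy]cyclohexa-2,4-dien-1-one (racemic) | O=C1C(c2ccc(OCc3ccc(OC)cc3)cc2)=C(O[Si](C(C)C)(C(C)C)C(C)C)C(OC(C)C)=C(c2ccc(OCc3ccc(OC)cc3)cc2)C1O[Si](C)(C)C(C)(C)C | intermediate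
18 | 2-[(tert-butyldimethylsilyl)oxy]-3,6-bis{4-[(4-methoxybenzyl)oxy]phenyl}-4-(propan-2-yloxy)-5-[(triisopropylsilyl)oxy]phenol | Oc1c(c2ccc(OCc3ccc(OC)cc3)cc2)c(O[Si](C(C)C)(C(C)C)C(C)C)c(OC(C)C)c(c2ccc(OCc3ccc(OC)cc3)cc2)c1O[Si](C)(C)C(C)(C)C | intermediate
19 | 2-[(tert-butyldimethylsilyl)oxy]-3,6-bis{4-[(4-methoxybenzyl)oxy]phenyl}-5-[(triisopropylsilyl)oxy]cyclohexa-2,5-diene-1,4-dione | O=C1C(c2ccc(OCc3ccc(OC)cc3)cc2)=C(O[Si](C(C)C)(C(C)C)C(C)C)C(=O)C(c2ccc(OCc3ccc(OC)cc3)cc2)=C1O[Si](C)(C)C(C)(C)C | intermediate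
20 | 2,5-dihydroxy-3,6-bis{4-[(4-methoxybenzyl)oxy]phenyl}cyclohexa-2,5-diene-1,4-dione | O=C1C(O)=C(c2ccc(OCc3ccc(OC)cc3)cc2)C(=O)C(O)=C1c1ccc(OCc2ccc(OC)cc2)cc1 | intermediate
21 | (2E)-but-2-en-1-ol | C/C=C/CO | starting material
22 | [(2S,3S)-3-methyloxiran-2-yl]methanol | C[C@@H]1O[C@H]1CO | intermediate
23 | (2R,3S)-3-methyloxirane-2-carbaldehyde | C[C@@H]1O[C@H]1C=O | intermediate
24 | methyl (2Z)-3-[(2S,3S)-3-methyloxiran-2-yl]prop-2-enoate | C[C@@H]1O[C@H]1/C=C\C(=O)OC | intermediate
25 | lithium (2Z)-3-[(2S,3S)-3-methyloxiran-2-yl]prop-2-enoate | C[C@@H]1O[C@H]1/C=C\C(=O)[O-].[Li+] | intermediate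
26 | (2Z)-3-[(2S,3S)-3-methyloxiran-2-yl]prop-2-enoic 2,4,6-trichlorobenzoic anhydride | C[C@@H]1O[C@H]1/C=C\C(=O)OC(=O)c1c(Cl)cc(Cl)cc1Cl | intermediate
27 | 2,5-bis{4-[(4-methoxybenzyl)oxy]phenyl}-3,6-dioxocyclohexa-1,4-diene-1,4-diyl bis{(2Z)-3-[(2S,3S)-3-methyloxiran-2-yl]prop-2-enoate} | C[C@@H]1O[C@H]1/C=C\C(=O)OC1=C(c2ccc(OCc3ccc(OC)cc3)cc2)C(=O)C(OC(=O)/C=C\[C@@H]2O[C@H]2C)=C(c2ccc(OCc3ccc(OC)cc3)cc2)C1=O | intermediate
28 | 2,5-bis(4-hydroxyphenyl)-3,6-dioxocyclohexa-1,4-diene-1,4-diyl bis{(2Z)-3-[(2S,3S)-3-methyloxiran-2-yl]prop-2-enoate} (CNP0407724.1) | C[C@@H]1O[C@H]1/C=C\C(=O)OC1=C(c2ccc(O)cc2)C(=O)C(OC(=O)/C=C\[C@@H]2O[C@H]2C)=C(c2ccc(O)cc2)C1=O | target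

**Summary**

Total step count: 14.
Longest linear sequence: 7 steps (steps 1, 2, 3, 7, 8, 13, 14 from 4-iodophenol; equally steps 4, 5, 6, 7, 8, 13, 14 from diisopropyl squarate).

Steps most likely to fail:

1. Step 7 (benzannulation). The transient vinylketene may dimerise or acylate the product phenol faster than the siloxyalkyne intercepts it, or the siloxyalkyne may be lost by hydrolysis at the reaction temperature. The fallback is known cross-coupling chemistry; it sets out from 2 and returns at 20. Miyaura borylation of 2 (B2pin2, PdCl2(dppf), KOAc, dioxane, 80 °C) should give 2-{4-[(4-methoxybenzyl)oxy]phenyl}-4,4,5,5-tetramethyl-1,3,2-dioxaborolane F1. Commercial tetrabromo-1,4-benzoquinone with NaOMe in MeOH should give 2,5-dibromo-3,6-dimethoxycyclohexa-2,5-diene-1,4-dione F2. Twofold Suzuki–Miyaura coupling of F2 with F1 (Pd(PPh3)4, K2CO3, dioxane/H2O, 80 °C) should give 2,5-dimethoxy-3,6-bis{4-[(4-methoxybenzyl)oxy]phenyl}cyclohexa-2,5-diene-1,4-dione F3. Hydrolysis of its two vinylogous methyl esters (NaOH, aqueous dioxane, then dilute HCl) leads back to 20.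

2. Step 13 (double acylation). The activated Z-enoyl unit may isomerise to E, the epoxide may be opened by the activated carboxyl group (lactonisation), or the second acylation may stall. The fallback reverses the polarity of the ester-forming step; it sets out from 20 and returns at 27. Treatment of 20 with (COCl)2 and catalytic DMF in CH2Cl2 should give 2,5-dichloro-3,6-bis{4-[(4-methoxybenzyl)oxy]phenyl}cyclohexa-2,5-diene-1,4-dione F4. Its two vinylogous acyl chlorides are then displaced by carboxylate 25 (Bu4NBr, MeCN, 0 °C → rt) by addition–elimination to give 27. The sensitive acid is never activated in this variant.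

3. Step 14 (final unmasking). The enol esters may be lost by hydrolysis or intermolecular acyl transfer to the freed phenols while the PMB groups are oxidised. The fallback changes the order of events; it sets out from 20 and returns at 28. PMB removal from 20 with CF3CO2H and anisole in CH2Cl2 at 0 °C should give 2,5-dihydroxy-3,6-bis(4-hydroxyphenyl)cyclohexa-2,5-diene-1,4-dione (atromentin) F5. Bu4NOH (2.0 equiv) should deprotonate only the two strongly acidic quinone hydroxyls to give bis(tetrabutylammonium) 2,5-bis(4-hydroxyphenyl)-3,6-dioxocyclohexa-1,4-diene-1,4-diolate F6. Acylation of F6 with mixed anhydride 26 (2.0 equiv, THF, −20 °C, no further base) should give 28 directly, the neutral phenols remaining unacylated.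

**Further compounds**

F1 | step 7 | 2-{4-[(4-methoxybenzyl)oxy]phenyl}-4,4,5,5-tetramethyl-1,3,2-dioxaborolane | COc1ccc(COc2ccc(B3OC(C)(C)C(C)(C)O3)cc2)cc1
F2 | step 7 | 2,5-dibromo-3,6-dimethoxycyclohexa-2,5-diene-1,4-dione | COC1=C(Br)C(=O)C(OC)=C(Br)C1=O
F3 | step 7 | 2,5-dimethoxy-3,6-bis{4-[(4-methoxybenzyl)oxy]phenyl}cyclohexa-2,5-diene-1,4-dione | COC1=C(c2ccc(OCc3ccc(OC)cc3)cc2)C(=O)C(OC)=C(c2ccc(OCc3ccc(OC)cc3)cc2)C1=O
F4 | step 13 | 2,5-dichloro-3,6-bis{4-[(4-methoxybenzyl)oxy]phenyl}cyclohexa-2,5-diene-1,4-dione | ClC1=C(c2ccc(OCc3ccc(OC)cc3)cc2)C(=O)C(Cl)=C(c2ccc(OCc3ccc(OC)cc3)cc2)C1=O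
F5 | step 14 | 2,5-dihydroxy-3,6-bis(4-hydroxyphenyl)cyclohexa-2,5-diene-1,4-dione (atromentin) | O=C1C(O)=C(c2ccc(O)cc2)C(=O)C(O)=C1c1ccc(O)cc1
F6 | step 14 | bis(tetrabutylammonium) 2,5-bis(4-hydroxyphenyl)-3,6-dioxocyclohexa-1,4-diene-1,4-diolate | CCCC[N+](CCCC)(CCCC)CCCC.CCCC[N+](CCCC)(CCCC)CCCC.[O-]C1=C(c2ccc(O)cc2)C(=O)C([O-])=C(c2ccc(O)cc2)C1=O
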